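(The runs were generated by integration from invented constants; scatter was added.)

In a one-step world, where substrate turns into target at a rate in proportion to the substrate, the fraction of substrate left falls by the same share each minute, so I watch the fraction left.

| flask | substrate | free catalyst | target | time |
|---|---|---|---|---|
| dawn | 0.120 M | 0.00240 M |  |  |
| summer | 0.360 M | 0.00240 M |  |  |
| spring | 0.120 M | 0.00120 M |  |  |
| noon | 0.120 M | 0.00240 M | 0.0600 M | 34 min |

Noon is the dawn charge plus target equal to half of the substrate, so the question is whether target changes that fall.

| run | time / min | [target] / M |
|---|---|---|
| dawn run | 1.2 | 0.0015 |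
| dawn run | 3.7 | 0.0056 |
| dawn run | 7.1 | 0.0108 |
| dawn run | 11 | 0.0171 |
| dawn run | 16 | 0.0253 |
| dawn run | 21 | 0.0341 |
| dawn run | 27 | 0.0452 |
| dawn run | 34 | 0.0581 |
| summer run | 1.2 | 8 × 10⁻⁴ |
| summer run | 3.7 | 8 × 10⁻⁴ |
| summer run | 7.1 | 0.0030 |
| summer run | 11 | 0.0044 |
| summer run | 16 | 0.0067 |
| summer run | 21 | 0.0090 |
| summer run | 27 | 0.0116 |
| summer run | 34 | 0.0147 |
| spring run | 1.2 | 1 × 10⁻⁴ |
| spring run | 3.7 | 0.0015 |
| spring run | 7.1 | 0.0023 |
| spring run | 11 | 0.0035 |
| spring run | 16 | 0.0063 |
| spring run | 21 | 0.0083 |
| spring run | 27 | 0.0111 |
| spring run | 34 | 0.0130 |

(each reading ± 4 × 10⁻⁴ M)

But dawn does not keep one share: it averages 0.0140 min⁻¹ over the first 11 min and 0.0195 min⁻¹ over 34 min, faster as substrate goes, and its fraction left at 34 min is 0.516.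

Target could do that, but summer, with 3.00 times the substrate, takes 27 min to reach 0.0116 M of target where dawn takes 7.1 min to reach 0.0108 M, so summer is slower at nearly the same target, and I read dawn's quickening as substrate leaving.

Spring, with half the catalyst, reaches 0.0111 M at 27 min, and dawn reaches 0.0108 M at 7.1 min, which is 3.80 times the time. The squared catalyst ratio is 4.00, and I carry it as the stretch: the factor by which a flask with the dawn substrate charge takes longer than dawn to reach any fraction left.

- Overall: substrate -> target, with free catalyst as catalyst.
- Constant volume, constant temperature.
- Readings of a species count what is bound in complexes too.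
- An order is taken over about fifteen percent of the charge, up and down.
- A share of target counts the target that was charged too.

1. the power of [free catalyst] that the first rate follows, about the charge of the dawn run; measure it at two percent of substrate made into target
2. the power of [substrate] that the first rate follows, about the charge of the dawn run; measure it at two percent of substrate made into target (one fixed amount of target, the same in the runs compared)
3. target in the noon run at 34 min, as a share of the substrate charged
4. which of these the readings show (the product speeds the reaction / the substrate ties up the catalyst / the substrate is lost by itself / an uncatalysed path runs beside)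

Noon's stretch is 1.00, so if target does nothing, noon's fraction left at 34 min is dawn's 0.516. My share, with the charged target counted, is 98.4 %.

The forecast gives orders 1.9 for catalyst and −0.9 for substrate, names this: the substrate ties up the catalyst, and puts noon at 93 %, below mine, on this ground: “The muted dawn rise hints at some product binding, so I expect somewhat lower”.

The flask gives orders 2.0 and −0.63, the substrate ties up the catalyst, and noon at 98.3 %, which is 5.3 percentage points above the forecast.

    free catalyst + substrate ⇌ catalyst-substrate complex, settled at all times (11.30 L mol⁻¹)
    catalyst-substrate complex + free catalyst → target + 2 free catalyst (1548 L mol⁻¹ min⁻¹)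
    catalyst-substrate complex + substrate ⇌ doubly bound catalyst, settled at all times (3.030 L mol⁻¹)

In noon, for the whole 34 min, free catalyst and substrate stand in fast balance with the catalyst-substrate complex and the doubly bound catalyst while the complex meets free catalyst and gives target, and noon's fraction left ends at 0.517. In spring the same step runs on half the catalyst, and dawn's 18.5 min to a quarter made, times the stretch, is 74.1 min, where spring stands at 74.4 min.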